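**Plan**

1. Retrosynthetic cuts, in order: the O6–acyl ester bond (side chain 31); the lactone C12–O8 bond, moved back to O6 (6,12-olide 25); C7–C8 (ten-membered ring, key step); then C11–C12 (CO), C6–C7 (alkynylation), C5–C6 (formylation), C3–C4 (carbomagnesiation), C1–C2 (oxirane) and C10–CH3 (carboalumination).
2. Enabling feature: C7 is flanked by oxygen on both C6 and C8 and carries the C11(=C13)–C12 acrylate. C12 can therefore be parked on O6 as a butenolide ring (O–C6–C7=C11–C12). This makes C13–C11=C7 a geometry-locked 2-acylallyl unit whose γ-carbon C7 closes onto a C8 aldehyde, after which the temporary 6,12-lactone is moved to O8.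
3. Forward order: chain C8→C3 (steps 1–3); C4/C5/C15 (step 4); C6 and C7/C11/C13 (steps 6–8); butenolide (step 9); unmasking of C13–Br and C8=O (steps 10–12); ten-membered carbocycle with the α-methylene 6,12-lactone (step 13); 8,12-lactone (step 14); esterification and desilylation (steps 18, 19).
4. Stereochemistry: C6 from catalyst-controlled alkynylation (step 7); C7 and C8 from C6 through the butenolide-locked allylchromium chair (step 13).
5. Olefin geometry: C1=C10 (E) from syn-carboalumination; C4=C5 from chelated anti-carbomagnesiation; side-chain E from a stabilised Wittig reaction.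

Key step: step 13

Remark: atoms are labelled with germacrane numbering (C1=C10, C4=C5, C6 acyloxy, C7, C8 lactone oxygen, C11=C13, C12 carbonyl, C14 methyl, C15 CH2OH).
Assumption: in step 7 the (S,S)-ProPhenol antipode is taken to deliver the alkynyl group to the Si face of enal 14. If a Mosher analysis of 17 shows the opposite sense, the (R,R) ligand is used with nothing else changed.

**Route**

Step 1
Reactants: 1 but-3-yn-1-ol
Product: 2 1-[(but-3-yn-1-yloxy)methyl]-4-methoxybenzene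
Conditions: NaH, 4-methoxybenzyl chloride, Bu4NI (cat.), THF/DMF, 0 °C → rt
Reagents that add atoms: 4-methoxybenzyl chloride, COc1ccc(CCl)cc1
Why: Williamson etherification masks the future C8 oxygen as a PMB ether that survives the organometallic steps and can later be removed oxidatively under neutral conditions.

Step 2
Reactants: 2 1-[(but-3-yn-1-yloxy)methyl]-4-methoxybenzene, 3 oxirane
Product: 6 (3E)-6-[(4-methoxybenzyl)oxy]-4-methylhex-3-en-1-ol, via alkenyldimethylalane 4 (not isolated), via lithium alkenylalanate 5 (not isolated)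
Conditions: Me3Al, Cp2ZrCl2 (25 mol %), CH2Cl2, 0 °C → rt; evaporate; n-BuLi, hexane/THF, −78 → 0 °C; oxirane, 0 °C → rt; aq. Rochelle salt/NH4Cl
Reagents that add atoms: trimethylaluminium, C[Al](C)C
Why: Zirconium-catalysed syn-methylalumination of the terminal alkyne (Negishi carboalumination) fixes the E geometry of C1=C10, and the derived alanate opens oxirane with retention at the alkenyl carbon to add C2 and C3.

Step 3
Reactants: 6 (3E)-6-[(4-methoxybenzyl)oxy]-4-methylhex-3-en-1-ol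
Product: 7 1-({[(3E)-6-bromo-3-methylhex-3-en-1-yl]oxy}methyl)-4-methoxybenzene
Conditions: CBr4, PPh3, CH2Cl2, 0 °C
Reagents that add atoms: carbon tetrabromide, BrC(Br)(Br)Br
Why: Appel bromination converts the primary homoallylic alcohol into the bromide under neutral conditions that leave the trisubstituted olefin and the PMB ether untouched.

Step 4
Reactants: 7 1-({[(3E)-6-bromo-3-methylhex-3-en-1-yl]oxy}methyl)-4-methoxybenzene, 8 prop-2-yn-1-ol
Product: 11 (2Z)-3-iodo-2-[(3E)-6-[(4-methoxybenzyl)oxy]-4-methylhex-3-en-1-yl]prop-2-en-1-ol, via Grignard reagent 9 (not isolated), via cyclic alkenylmagnesium alkoxide 10 (not isolated)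
Conditions: Mg, THF, rt (7 → 9); 8 pre-treated with EtMgBr (1.0 equiv), THF, 0 °C, then 9, CuI (15 mol %), rt → 35 °C; I2, −78 → 0 °C
Reagents that add atoms: iodine, II
Why: Copper-catalysed anti-carbomagnesiation of the propargylic alkoxide (Duboudin reaction) puts the alkyl group on C4 and magnesium on C5 chelated by the C15 alkoxide, so iodinolysis with retention should give the iodide cis to CH2OH, which is the C4=C5 geometry of the target.

Step 5
Reactants: 11 (2Z)-3-iodo-2-[(3E)-6-[(4-methoxybenzyl)oxy]-4-methylhex-3-en-1-yl]prop-2-en-1-ol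
Product: 12 tert-butyl{[(2Z)-3-iodo-2-[(3E)-6-[(4-methoxybenzyl)oxy]-4-methylhex-3-en-1-yl]prop-2-en-1-yl]oxy}diphenylsilane
Conditions: TBDPSCl, imidazole, CH2Cl2, rt
Reagents that add atoms: tert-butyl(chloro)diphenylsilane, CC(C)(C)[Si](Cl)(c1ccccc1)c1ccccc1
Why: Silylation gives the C15 oxygen a robust TBDPS ether that stays in place to the last step and can be told apart from the TBS ether introduced in step 7.

Step 6
Reactants: 12 tert-butyl{[(2Z)-3-iodo-2-[(3E)-6-[(4-methoxybenzyl)oxy]-4-methylhex-3-en-1-yl]prop-2-en-1-yl]oxy}diphenylsilane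
Product: 14 (2Z,6E)-3-{[(tert-butyldiphenylsilyl)oxy]methyl}-9-[(4-methoxybenzyl)oxy]-7-methylnona-2,6-dienal, via alkenyllithium 13 (not isolated)
Conditions: t-BuLi (2.1 equiv), Et2O, −78 °C; DMF, −78 → 0 °C; aq. NH4Cl
Reagents that add atoms: N,N-dimethylformamide, CN(C)C=O
Why: Iodine–lithium exchange proceeds with retention of the olefin geometry and formylation with DMF should give the Z-enal (C6), with ether at −78 °C holding back 1,4 O→C silyl migration in the γ-silyloxy alkenyllithium.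

Step 7
Reactants: 14 (2Z,6E)-3-{[(tert-butyldiphenylsilyl)oxy]methyl}-9-[(4-methoxybenzyl)oxy]-7-methylnona-2,6-dienal, 15 tert-butyldimethyl(prop-2-yn-1-yloxy)silane
Product: 17 (4R,5Z,9E)-1-[(tert-butyldimethylsilyl)oxy]-6-{[(tert-butyldiphenylsilyl)oxy]methyl}-12-[(4-methoxybenzyl)oxy]-10-methyldodeca-5,9-dien-2-yn-4-ol, via alkynylzinc 16 (not isolated)
Conditions: Me2Zn (3 equiv), (S,S)-ProPhenol (20 mol %), Ph3P=O (40 mol %), toluene, 0–4 °C
Reagents that add atoms: none
Why: Dinuclear zinc–ProPhenol catalysed enantioselective alkynylation, a reaction established for α,β-unsaturated aldehydes, adds the C7–C11–C13 unit to one face of the enal and so sets C6 (4R in 17) under catalyst control.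

Step 8
Reactants: 17 (4R,5Z,9E)-1-[(tert-butyldimethylsilyl)oxy]-6-{[(tert-butyldiphenylsilyl)oxy]methyl}-12-[(4-methoxybenzyl)oxy]-10-methyldodeca-5,9-dien-2-yn-4-ol
Product: 19 (2Z,4R,5Z,9E)-1-[(tert-butyldimethylsilyl)oxy]-6-{[(tert-butyldiphenylsilyl)oxy]methyl}-2-iodo-12-[(4-methoxybenzyl)oxy]-10-methyldodeca-2,5,9-trien-4-ol, via cyclic alkenylaluminate 18 (not isolated)
Conditions: Red-Al (2.5 equiv), THF, −20 → 0 °C; EtOAc; I2, THF, −78 → −20 °C
Reagents that add atoms: iodine, II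
Why: Alkoxide-directed trans-hydroalumination of the propargylic alcohol delivers hydride to C7 and aluminium to C11 in a five-membered oxaaluminacycle, and low-temperature iodinolysis with retention should give the iodide cis to the C6 carbinol before the β-silyloxy group can eliminate to an allene.

Step 9
Reactants: 19 (2Z,4R,5Z,9E)-1-[(tert-butyldimethylsilyl)oxy]-6-{[(tert-butyldiphenylsilyl)oxy]methyl}-2-iodo-12-[(4-methoxybenzyl)oxy]-10-methyldodeca-2,5,9-trien-4-ol
Product: 20 (5R)-3-{[(tert-butyldimethylsilyl)oxy]methyl}-5-[(1Z,5E)-2-{[(tert-butyldiphenylsilyl)oxy]methyl}-8-[(4-methoxybenzyl)oxy]-6-methylocta-1,5-dien-1-yl]furan-2(5H)-one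
Conditions: PdCl2(PPh3)2 (5 mol %), CO (1 atm), K2CO3, THF, rt
Reagents that add atoms: carbon monoxide, [C-]#[O+]
Why: Palladium-catalysed cyclocarbonylation of a (Z)-γ-hydroxy vinyl iodide (oxidative addition at C11–I, CO insertion to give C12, capture of the acylpalladium by the cis C6 hydroxyl) closes the butenolide that parks C12 on O6 and locks the C7=C11 geometry.

Step 10
Reactants: 20 (5R)-3-{[(tert-butyldimethylsilyl)oxy]methyl}-5-[(1Z,5E)-2-{[(tert-butyldiphenylsilyl)oxy]methyl}-8-[(4-methoxybenzyl)oxy]-6-methylocta-1,5-dien-1-yl]furan-2(5H)-one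
Product: 21 (5R)-3-(bromomethyl)-5-[(1Z,5E)-2-{[(tert-butyldiphenylsilyl)oxy]methyl}-8-[(4-methoxybenzyl)oxy]-6-methylocta-1,5-dien-1-yl]furan-2(5H)-one
Conditions: Ph3PBr2, CH2Cl2, 0 °C → rt
Reagents that add atoms: dibromotriphenylphosphorane, BrP(Br)(c1ccccc1)(c1ccccc1)c1ccccc1
Why: Dibromotriphenylphosphorane converts the primary allylic TBS ether directly into the C13 bromide through silyl/phosphonium exchange, a reaction to which the bulkier TBDPS ether and the PMB ether are much less prone.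

Step 11
Reactants: 21 (5R)-3-(bromomethyl)-5-[(1Z,5E)-2-{[(tert-butyldiphenylsilyl)oxy]methyl}-8-[(4-methoxybenzyl)oxy]-6-methylocta-1,5-dien-1-yl]furan-2(5H)-one
Product: 22 (5R)-3-(bromomethyl)-5-[(1Z,5E)-2-{[(tert-butyldiphenylsilyl)oxy]methyl}-8-hydroxy-6-methylocta-1,5-dien-1-yl]furan-2(5H)-one
Conditions: DDQ, CH2Cl2/pH 7 buffer (10:1), 0 °C
Reagents that add atoms: none
Why: Oxidative cleavage of the PMB ether by DDQ under buffered conditions frees the C8 hydroxyl without touching the allylic bromide, the butenolide or the silyl ether.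

Step 12
Reactants: 22 (5R)-3-(bromomethyl)-5-[(1Z,5E)-2-{[(tert-butyldiphenylsilyl)oxy]methyl}-8-hydroxy-6-methylocta-1,5-dien-1-yl]furan-2(5H)-one
Product: 23 (3E,7Z)-8-[(2R)-4-(bromomethyl)-5-oxo-2,5-dihydrofuran-2-yl]-7-{[(tert-butyldiphenylsilyl)oxy]methyl}-3-methylocta-3,7-dienal
Conditions: Dess–Martin periodinane, NaHCO3, CH2Cl2, 0 °C; crude aldehyde used at once
Reagents that add atoms: none
Why: Dess–Martin oxidation under buffered, non-basic conditions should give the β,γ-unsaturated C8 aldehyde without moving the C1=C10 double bond into conjugation.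

Step 13
Reactants: 23 (3E,7Z)-8-[(2R)-4-(bromomethyl)-5-oxo-2,5-dihydrofuran-2-yl]-7-{[(tert-butyldiphenylsilyl)oxy]methyl}-3-methylocta-3,7-dienal
Product: 25 (6R,7R,8S)-15-[(tert-butyldiphenylsilyl)oxy]-8α-hydroxygermacra-1(10)E,4Z,11(13)-trien-6α,12-olide, via allylchromium(III) species 24 (not isolated)
Conditions: CrCl2 (10 equiv), THF (5 % DMF), syringe-pump addition of 23 to 2 mM, rt; aq. NH4Cl
Reagents that add atoms: none
Why: CrCl2 reduces the allylic C13–Br bond in two one-electron steps to the σ-allylchromium(III) 24, which adds through its γ-carbon C7 to the tethered C8 aldehyde in a six-membered Zimmerman–Traxler chair (Cr–O=C8···C7=C11–C13) with allylic transposition, so that the C7–C8 bond, the C11=C13 methylene and the ten-membered ring arise together. The closest known reaction types are the intramolecular Nozaki–Hiyama–Kishi (Barbier-type) 2-(alkoxycarbonyl)allylation used to close ten-membered germacranolide carbocycles and the intermolecular Barbier allylation of β,γ-unsaturated aldehydes with 3-(bromomethyl)furan-2(5H)-ones. The carbocycle closes in a 10-exo-trig mode at the aldehyde (C8=O exocyclic) with SE2′ attack of the allyl unit (C11 exocyclic), and no other ring is formed in this step. C7 is controlled by the C6 stereocentre of the planar butenolide, C8 bonding to the face opposite the C6–C5 bond (6,7-trans ring fusion, 7R); C8 is controlled by the chair, in which C9 sits equatorial and the allyl geometry is locked by the ring (C6 cis to C12, trans to C13), which should give the 7,8-anti adduct (8S, 8α-OH). The step needs γ- over α-attack, cyclisation over oligomerisation and tolerance of the lactone, the silyl ether and the enolisable aldehyde; these are secured by the SE2′ preference of allylchromium reagents, by high dilution together with the two trisubstituted olefins that preorganise the chain, and by the non-basic, carbonyl-selective character of Cr(II)/Cr(III).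

Step 14
Reactants: 25 (6R,7R,8S)-15-[(tert-butyldiphenylsilyl)oxy]-8α-hydroxygermacra-1(10)E,4Z,11(13)-trien-6α,12-olide
Product: 26 (6R,7S,8S)-15-[(tert-butyldiphenylsilyl)oxy]-6α-hydroxygermacra-1(10)E,4Z,11(13)-trien-8α,12-olide
Conditions: DBU (0.2 equiv), toluene, rt
Reagents that add atoms: none
Why: Base-catalysed translactonisation (1,3-acyl shift through the C8 alkoxide and a bicyclic tetrahedral intermediate) moves C12 from O6 to O8 without touching a stereocentre, and is expected to be downhill because 6α,8α-dioxygenated germacra-1(10),4-dienolides are known to prefer lactone closure to O8.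

Step 15
Reactants: 27 glycolaldehyde dimer (1,4-dioxane-2,5-diol), 28 ethyl 2-(triphenyl-λ5-phosphanylidene)propanoate
Product: 29 ethyl (2E)-4-hydroxy-2-methylbut-2-enoate
Conditions: CH2Cl2, reflux
Reagents that add atoms: none
Why: Wittig olefination of monomeric glycolaldehyde with the stabilised α-methyl ylide should give the E-trisubstituted enoate of the side chain.

Step 16
Reactants: 29 ethyl (2E)-4-hydroxy-2-methylbut-2-enoate
Product: 30 ethyl (2E)-4-[(tert-butyldiphenylsilyl)oxy]-2-methylbut-2-enoate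
Conditions: TBDPSCl, imidazole, CH2Cl2, rt
Reagents that add atoms: tert-butyl(chloro)diphenylsilane, CC(C)(C)[Si](Cl)(c1ccccc1)c1ccccc1
Why: Silylation protects the side-chain hydroxyl with the same group as O15 so that one fluoride treatment finishes the synthesis.

Step 17
Reactants: 30 ethyl (2E)-4-[(tert-butyldiphenylsilyl)oxy]-2-methylbut-2-enoate
Product: 31 (2E)-4-[(tert-butyldiphenylsilyl)oxy]-2-methylbut-2-enoic acid
Conditions: LiOH·H2O, THF/MeOH/H2O, rt; 1 M HCl to pH 4
Reagents that add atoms: lithium hydroxide, [Li+].[OH-]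
Why: Saponification of the ethyl ester gives the acid while the TBDPS ether, stable to aqueous base, stays in place.

Step 18
Reactants: 26 (6R,7S,8S)-15-[(tert-butyldiphenylsilyl)oxy]-6α-hydroxygermacra-1(10)E,4Z,11(13)-trien-8α,12-olide, 31 (2E)-4-[(tert-butyldiphenylsilyl)oxy]-2-methylbut-2-enoic acid
Product: 33 (6R,7R,8S)-15-[(tert-butyldiphenylsilyl)oxy]-8α,12-olide 6-O-[(2E)-4-[(tert-butyldiphenylsilyl)oxy]-2-methylbut-2-enoate], via mixed anhydride 32 (not isolated)
Conditions: 31, 2,4,6-trichlorobenzoyl chloride, Et3N, toluene, rt; then 26, DMAP, rt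
Reagents that add atoms: none
Why: Yamaguchi esterification through mixed anhydride 32 acylates the only free hydroxyl, the allylic O6–H, while O15 is silylated and O8 is tied up in the lactone.

Step 19
Reactants: 33 (6R,7R,8S)-15-[(tert-butyldiphenylsilyl)oxy]-8α,12-olide 6-O-[(2E)-4-[(tert-butyldiphenylsilyl)oxy]-2-methylbut-2-enoate]
Product: 34 CNP0344932.1 (target)
Conditions: HF·pyridine, pyridine, THF, 0 °C → rt
Reagents that add atoms: none
Why: Buffered HF·pyridine removes both primary allylic TBDPS ethers without base, which should avoid acyl migration from O6 to the cis-disposed O15, translactonisation and conjugate addition to the α-methylene lactone.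

**Compound list**

1 | but-3-yn-1-ol | C#CCCO | starting material
2 | 1-[(but-3-yn-1-yloxy)methyl]-4-methoxybenzene | C#CCCOCc1ccc(OC)cc1 | intermediate
3 | oxirane | C1CO1 | starting material
4 | dimethyl[(1E)-4-[(4-methoxybenzyl)oxy]-2-methylbut-1-en-1-yl]alumane | COc1ccc(COCC/C(C)=C/[Al](C)C)cc1 | intermediate
5 | lithium butyl(dimethyl)[(1E)-4-[(4-methoxybenzyl)oxy]-2-methylbut-1-en-1-yl]aluminate | [Li+].CCCC[Al-](C)(C)/C=C(\C)CCOCc1ccc(OC)cc1 | intermediate
6 | (3E)-6-[(4-methoxybenzyl)oxy]-4-methylhex-3-en-1-ol | COc1ccc(COCC/C(C)=C/CCO)cc1 | intermediate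
7 | 1-({[(3E)-6-bromo-3-methylhex-3-en-1-yl]oxy}methyl)-4-methoxybenzene | COc1ccc(COCC/C(C)=C/CCBr)cc1 | intermediate
8 | prop-2-yn-1-ol | C#CCO | starting material
9 | bromo[(3E)-6-[(4-methoxybenzyl)oxy]-4-methylhex-3-en-1-yl]magnesium | COc1ccc(COCC/C(C)=C/CC[Mg]Br)cc1 | intermediate
10 | 4-[(3E)-6-[(4-methoxybenzyl)oxy]-4-methylhex-3-en-1-yl]-2,5-dihydro-1,2-oxamagnesole (cyclic Z-alkenylmagnesium alkoxide) | COc1ccc(COCC/C(C)=C/CCC2=C[Mg]OC2)cc1 | intermediate
11 | (2Z)-3-iodo-2-[(3E)-6-[(4-methoxybenzyl)oxy]-4-methylhex-3-en-1-yl]prop-2-en-1-ol | COc1ccc(COCC/C(C)=C/CC/C(CO)=C/I)cc1 | intermediate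
12 | tert-butyl{[(2Z)-3-iodo-2-[(3E)-6-[(4-methoxybenzyl)oxy]-4-methylhex-3-en-1-yl]prop-2-en-1-yl]oxy}diphenylsilane | COc1ccc(COCC/C(C)=C/CC/C(CO[Si](c2ccccc2)(c2ccccc2)C(C)(C)C)=C/I)cc1 | intermediate
13 | (Z)-alkenyllithium derived from 12 (lithium in place of iodine at C5) | COc1ccc(COCC/C(C)=C/CC/C(CO[Si](c2ccccc2)(c2ccccc2)C(C)(C)C)=C/[Li])cc1 | intermediate
14 | (2Z,6E)-3-{[(tert-butyldiphenylsilyl)oxy]methyl}-9-[(4-methoxybenzyl)oxy]-7-methylnona-2,6-dienal | COc1ccc(COCC/C(C)=C/CC/C(CO[Si](c2ccccc2)(c2ccccc2)C(C)(C)C)=C/C=O)cc1 | intermediate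
15 | tert-butyldimethyl(prop-2-yn-1-yloxy)silane | C#CCO[Si](C)(C)C(C)(C)C | starting material
16 | methyl{3-[(tert-butyldimethylsilyl)oxy]prop-1-yn-1-yl}zinc | C[Zn]C#CCO[Si](C)(C)C(C)(C)C | intermediate
17 | (4R,5Z,9E)-1-[(tert-butyldimethylsilyl)oxy]-6-{[(tert-butyldiphenylsilyl)oxy]methyl}-12-[(4-methoxybenzyl)oxy]-10-methyldodeca-5,9-dien-2-yn-4-ol | COc1ccc(COCC/C(C)=C/CC/C(CO[Si](c2ccccc2)(c2ccccc2)C(C)(C)C)=C/[C@@H](O)C#CCO[Si](C)(C)C(C)(C)C)cc1 | intermediate
18 | sodium 2,2-bis(2-methoxyethoxy)-2,5-dihydro-1,2-oxaaluminol-2-uide carrying CH2OTBS at C3 (C11) and the (R)-configured dienyl chain at C5 (C6) | [Na+].COc1ccc(COCC/C(C)=C/CC/C(CO[Si](c2ccccc2)(c2ccccc2)C(C)(C)C)=C/[C@H]2O[Al-](OCCOC)(OCCOC)C(CO[Si](C)(C)C(C)(C)C)=C2)cc1 | intermediate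
19 | (2Z,4R,5Z,9E)-1-[(tert-butyldimethylsilyl)oxy]-6-{[(tert-butyldiphenylsilyl)oxy]methyl}-2-iodo-12-[(4-methoxybenzyl)oxy]-10-methyldodeca-2,5,9-trien-4-ol | COc1ccc(COCC/C(C)=C/CC/C(CO[Si](c2ccccc2)(c2ccccc2)C(C)(C)C)=C/[C@@H](O)/C=C(\I)CO[Si](C)(C)C(C)(C)C)cc1 | intermediate
20 | (5R)-3-{[(tert-butyldimethylsilyl)oxy]methyl}-5-[(1Z,5E)-2-{[(tert-butyldiphenylsilyl)oxy]methyl}-8-[(4-methoxybenzyl)oxy]-6-methylocta-1,5-dien-1-yl]furan-2(5H)-one | COc1ccc(COCC/C(C)=C/CC/C(CO[Si](c2ccccc2)(c2ccccc2)C(C)(C)C)=C/[C@H]2OC(=O)C(CO[Si](C)(C)C(C)(C)C)=C2)cc1 | intermediate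
21 | (5R)-3-(bromomethyl)-5-[(1Z,5E)-2-{[(tert-butyldiphenylsilyl)oxy]methyl}-8-[(4-methoxybenzyl)oxy]-6-methylocta-1,5-dien-1-yl]furan-2(5H)-one | COc1ccc(COCC/C(C)=C/CC/C(CO[Si](c2ccccc2)(c2ccccc2)C(C)(C)C)=C/[C@H]2OC(=O)C(CBr)=C2)cc1 | intermediate
22 | (5R)-3-(bromomethyl)-5-[(1Z,5E)-2-{[(tert-butyldiphenylsilyl)oxy]methyl}-8-hydroxy-6-methylocta-1,5-dien-1-yl]furan-2(5H)-one | OCC/C(C)=C/CC/C(CO[Si](c1ccccc1)(c1ccccc1)C(C)(C)C)=C/[C@H]1OC(=O)C(CBr)=C1 | intermediate
23 | (3E,7Z)-8-[(2R)-4-(bromomethyl)-5-oxo-2,5-dihydrofuran-2-yl]-7-{[(tert-butyldiphenylsilyl)oxy]methyl}-3-methylocta-3,7-dienal | O=CC/C(C)=C/CC/C(CO[Si](c1ccccc1)(c1ccccc1)C(C)(C)C)=C/[C@H]1OC(=O)C(CBr)=C1 | intermediate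
24 | dichloro allylchromium(III) derived from 23 (CrCl2 in place of Br at C13) | O=CC/C(C)=C/CC/C(CO[Si](c1ccccc1)(c1ccccc1)C(C)(C)C)=C/[C@H]1OC(=O)C(C[Cr](Cl)Cl)=C1 | intermediate
25 | (3aR,4S,6E,10Z,11aR)-10-{[(tert-butyldiphenylsilyl)oxy]methyl}-4-hydroxy-6-methyl-3-methylidene-3a,4,5,8,9,11a-hexahydrocyclodeca[b]furan-2(3H)-one (trans-fused 6α,12-olide, 8α-OH, H-7α) | C=C1C(=O)O[C@@H]2/C=C(\CO[Si](c3ccccc3)(c3ccccc3)C(C)(C)C)CC/C=C(\C)C[C@H](O)[C@@H]12 | intermediate
26 | (3aS,4R,5Z,9E,11aS)-6-{[(tert-butyldiphenylsilyl)oxy]methyl}-4-hydroxy-10-methyl-3-methylidene-3a,4,7,8,11,11a-hexahydrocyclodeca[b]furan-2(3H)-one (trans-fused 8α,12-olide, 6α-OH, H-7α) | C=C1C(=O)O[C@H]2C/C(C)=C/CC/C(CO[Si](c3ccccc3)(c3ccccc3)C(C)(C)C)=C/[C@@H](O)[C@H]12 | intermediate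
27 | glycolaldehyde dimer (1,4-dioxane-2,5-diol) | OC1COC(O)CO1 | starting material
28 | ethyl 2-(triphenyl-λ5-phosphanylidene)propanoate | CCOC(=O)C(C)=P(c1ccccc1)(c1ccccc1)c1ccccc1 | starting material
29 | ethyl (2E)-4-hydroxy-2-methylbut-2-enoate | CCOC(=O)/C(C)=C/CO | intermediate
30 | ethyl (2E)-4-[(tert-butyldiphenylsilyl)oxy]-2-methylbut-2-enoate | CCOC(=O)/C(C)=C/CO[Si](c1ccccc1)(c1ccccc1)C(C)(C)C | intermediate
31 | (2E)-4-[(tert-butyldiphenylsilyl)oxy]-2-methylbut-2-enoic acid | OC(=O)/C(C)=C/CO[Si](c1ccccc1)(c1ccccc1)C(C)(C)C | intermediate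
32 | (2E)-4-[(tert-butyldiphenylsilyl)oxy]-2-methylbut-2-enoic 2,4,6-trichlorobenzoic anhydride | O=C(OC(=O)/C(C)=C/CO[Si](c1ccccc1)(c1ccccc1)C(C)(C)C)c1c(Cl)cc(Cl)cc1Cl | intermediate
33 | (3aR,4R,5Z,9E,11aS)-6-{[(tert-butyldiphenylsilyl)oxy]methyl}-10-methyl-3-methylidene-2-oxo-2,3,3a,4,7,8,11,11a-octahydrocyclodeca[b]furan-4-yl (2E)-4-[(tert-butyldiphenylsilyl)oxy]-2-methylbut-2-enoate | C=C1C(=O)O[C@H]2C/C(C)=C/CC/C(CO[Si](c3ccccc3)(c3ccccc3)C(C)(C)C)=C/[C@@H](OC(=O)/C(C)=C/CO[Si](c3ccccc3)(c3ccccc3)C(C)(C)C)[C@H]12 | intermediate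
34 | (3aR,4R,5Z,9E,11aS)-6-(hydroxymethyl)-10-methyl-3-methylidene-2-oxo-2,3,3a,4,7,8,11,11a-octahydrocyclodeca[b]furan-4-yl (2E)-4-hydroxy-2-methylbut-2-enoate (CNP0344932.1) | C=C1C(=O)O[C@H]2C/C(C)=C/CC/C(CO)=C/[C@@H](OC(=O)/C(C)=C/CO)[C@H]12 | target

**Step count and risks**

Total step count: 19. Longest linear sequence: 16 steps (steps 1–14, 18, 19); the side-chain acid takes steps 15–17.

Steps most likely to fail:

1. Step 13. What may go wrong:
   - oligomerisation competing with ring closure;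
   - vinylogous β-elimination of the lactone carboxylate from the allylchromium before it meets the aldehyde;
   - loss of facial control at C7 or C8;
   - conjugation of the β,γ-unsaturated aldehyde.

   Fallback (no temporary ring; the side chain is put on O6 first, so the lactone can only close to O8). It sets out from 19 and 31 and comes back at 33. Yamaguchi esterification of 19 with 31 gives the O6-acylated vinyl iodide F1. Palladium-catalysed methoxycarbonylation (PdCl2(PPh3)2, CO, MeOH, Et3N) gives the methyl (Z)-enoate F2, which cannot lactonise. Ph3PBr2 turns its TBS ether into the allylic bromide F3. DDQ frees the primary alcohol F4, and Dess–Martin oxidation gives the aldehyde F5. Chromium(II)-mediated cyclisation of F5 at high dilution, the form of this macrocyclisation closest to the known germacranolide ring closures, followed by lactonisation of the C8 chromium alkoxide on the methyl ester, should give 33. Stereocontrol then rests on the chair and on macrocyclic preference alone.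

2. Step 14. What may go wrong:
   - the acyl shift stops at an unfavourable equilibrium;
   - base causes migration of the exocyclic methylene into the ring or conjugate addition;
   - the same equilibrium leaks during the acylation of step 18.

   Fallback (irreversible, kinetically controlled relactonisation instead of equilibration). It sets out from 25 and comes back at 26. Hydrolysis with LiOH in THF/H2O at 0 °C gives the 6α,8α-dihydroxy seco acid F6. Lactonisation under Yamaguchi conditions at high dilution should then close on the less hindered O8 hydroxyl, since O6 is shielded by the cis CH2OTBDPS group, to give 26. If neither route gives 26, the fallback of step 13 avoids the transposition altogether.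

3. Step 7. What may go wrong:
   - insufficient enantiofacial discrimination on a Z-β,β-disubstituted enal;
   - Z→E isomerisation of the enal under the Lewis-acidic zinc conditions.

   Fallback (racemic addition, then oxidation and reagent-controlled reduction). It sets out from 14 and 15 and comes back at 17. Addition of the lithium acetylide of 15 (n-BuLi, THF, −78 °C) to 14 gives the racemic propargylic alcohol F7. MnO2 oxidation gives the alkenyl alkynyl ketone F8. Corey–Bakshi–Shibata reduction with the (R)-methyl oxazaborolidine and catecholborane, on the model in which the alkynyl arm is the small substituent, should give 17; the sense is checked by Mosher analysis as before.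

Further compounds
F1 | step 13 | (2Z,4R,5Z,9E)-1-[(tert-butyldimethylsilyl)oxy]-6-{[(tert-butyldiphenylsilyl)oxy]methyl}-2-iodo-12-[(4-methoxybenzyl)oxy]-10-methyldodeca-2,5,9-trien-4-yl (2E)-4-[(tert-butyldiphenylsilyl)oxy]-2-methylbut-2-enoate | COc1ccc(COCC/C(C)=C/CC/C(CO[Si](c2ccccc2)(c2ccccc2)C(C)(C)C)=C/[C@@H](OC(=O)/C(C)=C/CO[Si](c2ccccc2)(c2ccccc2)C(C)(C)C)/C=C(\I)CO[Si](C)(C)C(C)(C)C)cc1
F2 | step 13 | methyl (Z)-enoate from F1 (CO2Me in place of iodine at C11, cis to C6) | COc1ccc(COCC/C(C)=C/CC/C(CO[Si](c2ccccc2)(c2ccccc2)C(C)(C)C)=C/[C@@H](OC(=O)/C(C)=C/CO[Si](c2ccccc2)(c2ccccc2)C(C)(C)C)/C=C(\C(=O)OC)CO[Si](C)(C)C(C)(C)C)cc1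
F3 | step 13 | methyl (E)-2-(bromomethyl)enoate from F2 (C13 bromide) | COc1ccc(COCC/C(C)=C/CC/C(CO[Si](c2ccccc2)(c2ccccc2)C(C)(C)C)=C/[C@@H](OC(=O)/C(C)=C/CO[Si](c2ccccc2)(c2ccccc2)C(C)(C)C)/C=C(\C(=O)OC)CBr)cc1
F4 | step 13 | primary alcohol from F3 (free C8 hydroxyl) | OCC/C(C)=C/CC/C(CO[Si](c1ccccc1)(c1ccccc1)C(C)(C)C)=C/[C@@H](OC(=O)/C(C)=C/CO[Si](c1ccccc1)(c1ccccc1)C(C)(C)C)/C=C(\C(=O)OC)CBr
F5 | step 13 | aldehyde from F4 (C8 aldehyde, acyclic cyclisation precursor) | O=CC/C(C)=C/CC/C(CO[Si](c1ccccc1)(c1ccccc1)C(C)(C)C)=C/[C@@H](OC(=O)/C(C)=C/CO[Si](c1ccccc1)(c1ccccc1)C(C)(C)C)/C=C(\C(=O)OC)CBr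
F6 | step 14 | 2-[(1R,2R,10S)-4-{[(tert-butyldiphenylsilyl)oxy]methyl}-2,10-dihydroxy-8-methylcyclodeca-3,7-dien-1-yl]prop-2-enoic acid (6α,8α-dihydroxy seco acid) | C=C(C(=O)O)[C@@H]1[C@@H](O)C/C(C)=C/CC/C(CO[Si](c2ccccc2)(c2ccccc2)C(C)(C)C)=C/[C@H]1O
F7 | step 7 | racemic (5Z,9E)-1-[(tert-butyldimethylsilyl)oxy]-6-{[(tert-butyldiphenylsilyl)oxy]methyl}-12-[(4-methoxybenzyl)oxy]-10-methyldodeca-5,9-dien-2-yn-4-ol | COc1ccc(COCC/C(C)=C/CC/C(CO[Si](c2ccccc2)(c2ccccc2)C(C)(C)C)=C/C(O)C#CCO[Si](C)(C)C(C)(C)C)cc1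
F8 | step 7 | (5Z,9E)-1-[(tert-butyldimethylsilyl)oxy]-6-{[(tert-butyldiphenylsilyl)oxy]methyl}-12-[(4-methoxybenzyl)oxy]-10-methyldodeca-5,9-dien-2-yn-4-one | COc1ccc(COCC/C(C)=C/CC/C(CO[Si](c2ccccc2)(c2ccccc2)C(C)(C)C)=C/C(=O)C#CCO[Si](C)(C)C(C)(C)C)cc1
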